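**Retrosynthetic overview**

- The last C–C bond made joins the enone β-carbon to C5 of ring B. It comes from a Mizoroki–Heck coupling of a 5-bromo-2,3-dihydrobenzofuran with a bis-silylated ring A aryl vinyl ketone (built from 2,4-dihydroxyacetophenone and prenyl bromide). Global desilylation ends the route.
- The strategy rests on the five-membered ring O1–C2–C3–C3a–C7a of ring B. C3 is a benzylic carbinol carbon on C3a, and C2 carries the ring oxygen O1, which sits on the neighbouring arene carbon C7a. If the C2–C3 bond is opened and the C3 oxygen is bonded to C2 instead, the ring becomes the six-membered acetal ring of a salicyl alcohol acetal (a 4H-1,3-benzodioxin) whose one stereocentre is the acetal carbon.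
- Key disconnection: [1,2]-Wittig ring contraction of the C4-lithiated benzodioxin. It forms C2–C3, closes the dihydrofuran ring and sets C3 trans to the C2 side chain.
- The acetal centre is secured as one diastereomer of the (−)-menthyl glyoxylate acetal of salicyl alcohol. MeMgBr then turns the ester into the CMe2–O group.
- Ring order: both benzene rings are bought. The 1,3-dioxin ring is closed in step 1 and contracted to the dihydrofuran ring in step 4. No other ring is formed.

Key step: step 4

Assumption: the two C2 epimers of the menthyl ester formed in step 1 can be separated, the acetal carbon is configurationally stable to base once the ester is gone, and the C2 configuration of 3 is to be assigned by X-ray analysis against the menthyl group.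

**Route**

Step 1
Reactants: 1 2-hydroxybenzyl alcohol; 2 (1R,2S,5R)-menthyl 2,2-dihydroxyacetate ((−)-menthyl glyoxylate hydrate)
Product: 3 (1R,2S,5R)-menthyl (2S)-4H-1,3-benzodioxine-2-carboxylate
Conditions: TsOH·H2O (5 mol %), PhMe, reflux, Dean–Stark; the two C2 epimers separated (SiO2, then crystallisation); the unwanted (2R)-epimer returned to TsOH, PhMe, reflux, which re-establishes the epimer mixture, and separated again
Reagents that add atoms: none
Why: Acid-catalysed acetalisation of an aldehyde hydrate with a 1,3-diol under azeotropic removal of water should close the 1,3-dioxin ring; the acetal centre forms without control, so the (2S)-ester is obtained by separating the two menthyl ester diastereomers, and because ring closure is reversible through the ring-opened oxocarbenium ion, the unwanted (2R)-epimer is re-equilibrated by the same acid and not lost.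

Step 2
Reactants: 3 (1R,2S,5R)-menthyl (2S)-4H-1,3-benzodioxine-2-carboxylate
Product: 5 2-[(2S)-4H-1,3-benzodioxin-2-yl]propan-2-ol, via methyl ketone 4 (not isolated)
Conditions: MeMgBr (4 equiv), THF, −20 °C → rt; aq NH4Cl
Reagents that add atoms: methylmagnesium bromide, C[Mg]Br
Why: Double Grignard addition to the ester through methyl ketone 4 gives the tertiary alcohol and releases the auxiliary as menthol; chelation-assisted addition to the α,α-dialkoxy carbonyl groups should be faster than enolisation, and any ketone that does enolise returns on work-up as ketone and not as epimerised carbinol, so the acetal centre of 5 is not touched (optical purity to be checked by chiral HPLC).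

Step 3
Reactants: 5 2-[(2S)-4H-1,3-benzodioxin-2-yl]propan-2-ol
Product: 6 (2S)-2-[2-(triethylsilyloxy)propan-2-yl]-4H-1,3-benzodioxine
Conditions: Et3SiCl, imidazole, 4-(dimethylamino)pyridine (cat.), DMF, 40 °C
Reagents that add atoms: chlorotriethylsilane, CC[Si](Cl)(CC)CC
Why: Silylation of the tertiary alcohol under basic conditions leaves the acid-sensitive acetal intact and installs a group that tolerates sec-BuLi and is removed by fluoride at the end.

Step 4
Reactants: 6 (2S)-2-[2-(triethylsilyloxy)propan-2-yl]-4H-1,3-benzodioxine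
Product: 9 (2R,3R)-2-[2-(triethylsilyloxy)propan-2-yl]-2,3-dihydro-1-benzofuran-3-ol, via C4-lithiated acetal 7 (not isolated), via lithium alkoxide 8 (not isolated)
Conditions: sec-BuLi (1.3 equiv), THF, −78 °C (→ −40 °C if needed); sat. aq NH4Cl
Reagents that add atoms: none
Why: Proposed new method: sec-BuLi should remove a C4 proton, which is both benzylic and α to O3 and so the kinetically most acidic C–H of 6; the carbanion 7 should then undergo the [1,2]-Wittig shift, in which the O3–C2 bond breaks homolytically to a ketyl radical anion at C4 and an O1-stabilised radical at C2 that remain joined through the arene and O1 and recombine carbon to carbon. The closest known reaction type is the acetal [1,2]-Wittig rearrangement of O-benzyl glycosides and related benzyl acetals to α-alkoxy carbinols, which proceeds under such conditions with retention at the migrating acetal carbon; its use to contract a 4H-1,3-benzodioxin is untested. The dihydrofuran ring (O1–C2–C3–C3a–C7a) closes by coupling of the two radical centres within the tethered pair, a five-membered closure in which the new C2–C3 bond replaces the broken C2–O3 bond. C2 should keep its configuration because the ketyl carbon lies next to the departing oxygen and bonds to the same face of the C2 radical before rotation about O1–C2 can intervene, so (S)-6 maps onto (2R), the change of descriptor being a priority effect only. The new C3 centre is set as the ketyl turns about C3a–C3 toward C2, which should place the O–Li group on the face away from the bulky CMe2OSiEt3 group (trans, 3R). The step needs C4 lithiation to outrun ortho-lithiation at C8 and the shift to outrun α-elimination; the doubly activated C4–H bonds, the inability of ring-held O3 to chelate lithium toward C8, the low temperature and the high migratory aptitude of an oxygen-substituted secondary carbon are what should secure this.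

Step 5
Reactants: 9 (2R,3R)-2-[2-(triethylsilyloxy)propan-2-yl]-2,3-dihydro-1-benzofuran-3-ol
Product: 10 (2R,3R)-3-(triethylsilyloxy)-2-[2-(triethylsilyloxy)propan-2-yl]-2,3-dihydro-1-benzofuran
Conditions: Et3SiCl, imidazole, 4-(dimethylamino)pyridine (cat.), DMF, rt
Reagents that add atoms: chlorotriethylsilane, CC[Si](Cl)(CC)CC
Why: Base-mediated silylation of the secondary benzylic alcohol avoids the ionisation and dehydration to a benzofuran that acid would invite; with the same silyl group on both oxygens, any 1,5 oxygen-to-oxygen silyl shift in alkoxide 8 converges on the same product.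

Step 6
Reactants: 10 (2R,3R)-3-(triethylsilyloxy)-2-[2-(triethylsilyloxy)propan-2-yl]-2,3-dihydro-1-benzofuran
Product: 11 (2R,3R)-5-bromo-3-(triethylsilyloxy)-2-[2-(triethylsilyloxy)propan-2-yl]-2,3-dihydro-1-benzofuran
Conditions: NBS, MeCN, 0 °C → rt, dark
Reagents that add atoms: N-bromosuccinimide, O=C1CCC(=O)N1Br
Why: Electrophilic aromatic bromination of an alkyl aryl ether with NBS in MeCN is para-selective, so bromine should enter at C5 (para to O1) in preference to C7 (ortho to O1); polar conditions in the dark avoid radical attack at the C3–H bond.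

Step 7
Reactants: 12 1-(2,4-dihydroxyphenyl)ethan-1-one (2,4-dihydroxyacetophenone); 13 1-bromo-3-methylbut-2-ene (prenyl bromide)
Product: 14 1-[2,4-dihydroxy-3-(3-methylbut-2-en-1-yl)phenyl]ethan-1-one
Conditions: KOH (10% aq), 0 °C → rt
Reagents that add atoms: none
Why: C-Alkylation of the resorcinol-type phenoxide in water, where hydrogen bonding shields the oxygens, should go mainly to C3 between the two oxygen functions (phenoxide C-prenylation); regioselectivity is expected to be modest and the 5-prenyl and O-prenyl isomers are removed by chromatography.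

Step 8
Reactants: 14 1-[2,4-dihydroxy-3-(3-methylbut-2-en-1-yl)phenyl]ethan-1-one
Product: 15 1-[2,4-bis(tert-butyldimethylsilyloxy)-3-(3-methylbut-2-en-1-yl)phenyl]ethan-1-one
Conditions: t-BuMe2SiCl (3 equiv), imidazole, 4-(dimethylamino)pyridine (cat.), DMF, 50 °C
Reagents that add atoms: tert-butylchlorodimethylsilane, CC(C)(C)[Si](C)(C)Cl
Why: Silyl ether formation on both phenols, with heat and nucleophilic catalysis to overcome the hydrogen bond and flanking groups at the 2-hydroxyl; the 2-O-silyl group later blocks oxa-Michael closure of the vinyl ketone to a chromanone.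

Step 9
Reactants: 15 1-[2,4-bis(tert-butyldimethylsilyloxy)-3-(3-methylbut-2-en-1-yl)phenyl]ethan-1-one
Product: 17 1-[2,4-bis(tert-butyldimethylsilyloxy)-3-(3-methylbut-2-en-1-yl)phenyl]-3-(dimethylamino)propan-1-one, via lithium enolate 16 (not isolated)
Conditions: LiN(SiMe3)2, THF, −78 °C; then CH2=NMe2+ I−, −78 °C → rt
Reagents that add atoms: N,N-dimethylmethyleneiminium iodide (Eschenmoser's salt), C=[N+](C)C.[I-]
Why: Kinetic enolate formation followed by Mannich aminomethylation with Eschenmoser's salt gives the β-amino ketone; the aryl silyl ethers should survive the non-nucleophilic amide base, and the enolate is trapped at low temperature before oxygen-to-oxygen silyl transfer from the 2-O-silyl group can compete.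

Step 10
Reactants: 17 1-[2,4-bis(tert-butyldimethylsilyloxy)-3-(3-methylbut-2-en-1-yl)phenyl]-3-(dimethylamino)propan-1-one
Product: 19 1-[2,4-bis(tert-butyldimethylsilyloxy)-3-(3-methylbut-2-en-1-yl)phenyl]prop-2-en-1-one, via ammonium iodide 18 (not isolated)
Conditions: MeI, Et2O, rt; evaporate; NaHCO3 (aq)/CH2Cl2, rt; used at once (trace BHT)
Reagents that add atoms: none
Why: Quaternisation of the amine and mild base-induced E1cB (Hofmann-type) loss of trimethylamine from the β-ammonium ketone unveil the aryl vinyl ketone, which is carried on immediately because such enones polymerise.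

Step 11
Reactants: 11 (2R,3R)-5-bromo-3-(triethylsilyloxy)-2-[2-(triethylsilyloxy)propan-2-yl]-2,3-dihydro-1-benzofuran; 19 1-[2,4-bis(tert-butyldimethylsilyloxy)-3-(3-methylbut-2-en-1-yl)phenyl]prop-2-en-1-one
Product: 20 (E)-1-[2,4-bis(tert-butyldimethylsilyloxy)-3-(3-methylbut-2-en-1-yl)phenyl]-3-{(2R,3R)-3-(triethylsilyloxy)-2-[2-(triethylsilyloxy)propan-2-yl]-2,3-dihydro-1-benzofuran-5-yl}prop-2-en-1-one
Conditions: Pd2(dba)3 [tris(dibenzylideneacetone)dipalladium] (2.5 mol %), [HP(t-Bu)3]BF4 (10 mol %), Cy2NMe, 1,4-dioxane, 70 °C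
Reagents that add atoms: none
Why: Mizoroki–Heck coupling, in which oxidative addition of the aryl bromide to zerovalent palladium bearing P(t-Bu)3, syn insertion of the terminal enone alkene and syn β-hydride elimination should give only the (E)-chalcone; the trisubstituted prenyl alkene is too hindered to insert and the stereocentres are not involved.

Step 12
Reactants: 20 (E)-1-[2,4-bis(tert-butyldimethylsilyloxy)-3-(3-methylbut-2-en-1-yl)phenyl]-3-{(2R,3R)-3-(triethylsilyloxy)-2-[2-(triethylsilyloxy)propan-2-yl]-2,3-dihydro-1-benzofuran-5-yl}prop-2-en-1-one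
Product: 21 Paratocarpin G, (E)-1-[2,4-dihydroxy-3-(3-methylbut-2-en-1-yl)phenyl]-3-[(2R,3R)-3-hydroxy-2-(2-hydroxypropan-2-yl)-2,3-dihydro-1-benzofuran-5-yl]prop-2-en-1-one
Conditions: Bu4NF (6 equiv), AcOH (6 equiv), THF, 0 °C → rt
Reagents that add atoms: none
Why: Fluoride-mediated cleavage of all four silyl ethers, buffered with acetic acid so that neither base-induced flavanone closure of the 2'-hydroxychalcone nor acid-induced dehydration of the benzylic C3 alcohol is favoured; C2 and C3 are untouched.

**Compound list**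

1 | 2-hydroxybenzyl alcohol | OCc1ccccc1O | starting material
2 | (1R,2S,5R)-menthyl 2,2-dihydroxyacetate ((−)-menthyl glyoxylate hydrate) | O=C(O[C@@H]1C[C@H](C)CC[C@H]1C(C)C)C(O)O | starting material
3 | (1R,2S,5R)-menthyl (2S)-4H-1,3-benzodioxine-2-carboxylate | c1ccc2c(c1)CO[C@H](C(=O)O[C@@H]3C[C@H](C)CC[C@H]3C(C)C)O2 | intermediate
4 | 1-[(2S)-4H-1,3-benzodioxin-2-yl]ethan-1-one (methyl ketone) | c1ccc2c(c1)CO[C@H](C(C)=O)O2 | intermediate (not isolated)
5 | 2-[(2S)-4H-1,3-benzodioxin-2-yl]propan-2-ol | c1ccc2c(c1)CO[C@H](C(C)(C)O)O2 | intermediate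
6 | (2S)-2-[2-(triethylsilyloxy)propan-2-yl]-4H-1,3-benzodioxine | c1ccc2c(c1)CO[C@H](C(C)(C)O[Si](CC)(CC)CC)O2 | intermediate
7 | (2S)-4-lithio-2-[2-(triethylsilyloxy)propan-2-yl]-4H-1,3-benzodioxine (C4 undefined) | c1ccc2c(c1)C([Li])O[C@H](C(C)(C)O[Si](CC)(CC)CC)O2 | intermediate (not isolated)
8 | lithium (2R,3R)-2-[2-(triethylsilyloxy)propan-2-yl]-2,3-dihydro-1-benzofuran-3-olate | c1ccc2c(c1)[C@@H](O[Li])[C@H](C(C)(C)O[Si](CC)(CC)CC)O2 | intermediate (not isolated)
9 | (2R,3R)-2-[2-(triethylsilyloxy)propan-2-yl]-2,3-dihydro-1-benzofuran-3-ol | c1ccc2c(c1)[C@@H](O)[C@H](C(C)(C)O[Si](CC)(CC)CC)O2 | intermediate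
10 | (2R,3R)-3-(triethylsilyloxy)-2-[2-(triethylsilyloxy)propan-2-yl]-2,3-dihydro-1-benzofuran | c1ccc2c(c1)[C@@H](O[Si](CC)(CC)CC)[C@H](C(C)(C)O[Si](CC)(CC)CC)O2 | intermediate
11 | (2R,3R)-5-bromo-3-(triethylsilyloxy)-2-[2-(triethylsilyloxy)propan-2-yl]-2,3-dihydro-1-benzofuran | Brc1ccc2c(c1)[C@@H](O[Si](CC)(CC)CC)[C@H](C(C)(C)O[Si](CC)(CC)CC)O2 | intermediate
12 | 1-(2,4-dihydroxyphenyl)ethan-1-one | CC(=O)c1ccc(O)cc1O | starting material
13 | 1-bromo-3-methylbut-2-ene | CC(C)=CCBr | starting material
14 | 1-[2,4-dihydroxy-3-(3-methylbut-2-en-1-yl)phenyl]ethan-1-one | CC(=O)c1ccc(O)c(CC=C(C)C)c1O | intermediate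
15 | 1-[2,4-bis(tert-butyldimethylsilyloxy)-3-(3-methylbut-2-en-1-yl)phenyl]ethan-1-one | CC(=O)c1ccc(O[Si](C)(C)C(C)(C)C)c(CC=C(C)C)c1O[Si](C)(C)C(C)(C)C | intermediate
16 | lithium enolate of 15 | C=C(O[Li])c1ccc(O[Si](C)(C)C(C)(C)C)c(CC=C(C)C)c1O[Si](C)(C)C(C)(C)C | intermediate (not isolated)
17 | 1-[2,4-bis(tert-butyldimethylsilyloxy)-3-(3-methylbut-2-en-1-yl)phenyl]-3-(dimethylamino)propan-1-one | CN(C)CCC(=O)c1ccc(O[Si](C)(C)C(C)(C)C)c(CC=C(C)C)c1O[Si](C)(C)C(C)(C)C | intermediate
18 | 3-[2,4-bis(tert-butyldimethylsilyloxy)-3-(3-methylbut-2-en-1-yl)phenyl]-N,N,N-trimethyl-3-oxopropan-1-aminium iodide | C[N+](C)(C)CCC(=O)c1ccc(O[Si](C)(C)C(C)(C)C)c(CC=C(C)C)c1O[Si](C)(C)C(C)(C)C.[I-] | intermediate (not isolated)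
19 | 1-[2,4-bis(tert-butyldimethylsilyloxy)-3-(3-methylbut-2-en-1-yl)phenyl]prop-2-en-1-one | C=CC(=O)c1ccc(O[Si](C)(C)C(C)(C)C)c(CC=C(C)C)c1O[Si](C)(C)C(C)(C)C | intermediate
20 | (E)-1-[2,4-bis(tert-butyldimethylsilyloxy)-3-(3-methylbut-2-en-1-yl)phenyl]-3-{(2R,3R)-3-(triethylsilyloxy)-2-[2-(triethylsilyloxy)propan-2-yl]-2,3-dihydro-1-benzofuran-5-yl}prop-2-en-1-one | CC(C)=CCc1c(O[Si](C)(C)C(C)(C)C)ccc(C(=O)/C=C/c2ccc3c(c2)[C@@H](O[Si](CC)(CC)CC)[C@H](C(C)(C)O[Si](CC)(CC)CC)O3)c1O[Si](C)(C)C(C)(C)C | intermediate
21 | Paratocarpin G | CC(C)=CCc1c(O)ccc(C(=O)/C=C/c2ccc3c(c2)[C@@H](O)[C@H](C(C)(C)O)O3)c1O | target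

**Step count and risks**

Total step count: 12. Longest linear sequence: 8 steps (steps 1–6, then 11 and 12).

Steps most likely to fail:

1. Step 4 (key step). Lithiation ortho to O1 at C8 or at the acetal carbon may outrun benzylic lithiation, the lithiated acetal may open by α-elimination instead of rearranging, and the radical pair may recombine with erosion of the C2 configuration or without trans control at C3. The fallback uses known epoxide chemistry, sets out from 1 and returns at 10. Compound 1 would be oxidised with MnO2 to salicylaldehyde F1 and silylated (i-Pr3SiCl, imidazole) to 2-(triisopropylsilyloxy)benzaldehyde F2, and 2-methylprop-1-enylmagnesium bromide would then give racemic 3-methyl-1-[2-(triisopropylsilyloxy)phenyl]but-2-en-1-ol F3. Sharpless kinetic resolution [Ti(OiPr)4, L-(+)-diisopropyl tartrate, t-BuOOH, 4 Å sieves, CH2Cl2, −20 °C], run past half conversion, should consume the (R)-alcohol as the erythro epoxy alcohol (S)-[(2S)-3,3-dimethyloxiran-2-yl][2-(triisopropylsilyloxy)phenyl]methanol F4, which is discarded, and leave (S)-3-methyl-1-[2-(triisopropylsilyloxy)phenyl]but-2-en-1-ol F5. Hydroxyl-directed epoxidation of the recovered alcohol with mCPBA/NaHCO3 should be threo-selective because of allylic 1,3-strain with the cis methyl group, giving (R)-[(2S)-3,3-dimethyloxiran-2-yl][2-(triisopropylsilyloxy)phenyl]methanol F6. Bu4NF then frees the phenoxide, which should open the epoxide in 5-exo fashion at its secondary carbon with inversion to give (2R,3R)-2-(2-hydroxypropan-2-yl)-2,3-dihydro-1-benzofuran-3-ol F7, and double silylation (Et3SiCl, imidazole, 4-(dimethylamino)pyridine, DMF, 40 °C) returns to 10.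

2. Step 1. Acid-promoted self-condensation of salicyl alcohol through its benzylic cation may outpace acetalisation of the electron-poor glyoxylate, or the two menthyl ester epimers may resist separation on scale. The fallback replaces the auxiliary by a simple aldehyde and enantiomer separation, sets out from 1 and returns at 6. Methyl 2-hydroxy-2-methylpropanoate would be silylated (Et3SiOTf, 2,6-lutidine) to methyl 2-methyl-2-(triethylsilyloxy)propanoate F8 and half-reduced (i-Bu2AlH, CH2Cl2, −78 °C) to 2-methyl-2-(triethylsilyloxy)propanal F9. This non-enolisable aldehyde would be condensed with 1 (pyridinium p-toluenesulfonate, MgSO4, CH2Cl2) to racemic 2-[2-(triethylsilyloxy)propan-2-yl]-4H-1,3-benzodioxine F10, and the enantiomers separated by preparative chromatography on a chiral stationary phase to give 6.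

3. Step 11. Vinyl ketone 19 may polymerise or dimerise under the warm basic conditions, or slow oxidative addition of the electron-rich bromide may lead to reduction of 11. The fallback replaces the Heck coupling by an aldol condensation, sets out from 11 and returns at 20. Bromine–lithium exchange (n-BuLi, THF, −78 °C) and trapping with DMF would give (2R,3R)-3-(triethylsilyloxy)-2-[2-(triethylsilyloxy)propan-2-yl]-2,3-dihydro-1-benzofuran-5-carbaldehyde F11. Its addition at −78 °C to lithium enolate 16 (from 15 and LiN(SiMe3)2) would give the β-hydroxy ketone 1-[2,4-bis(tert-butyldimethylsilyloxy)-3-(3-methylbut-2-en-1-yl)phenyl]-3-hydroxy-3-{(2R,3R)-3-(triethylsilyloxy)-2-[2-(triethylsilyloxy)propan-2-yl]-2,3-dihydro-1-benzofuran-5-yl}propan-1-one F12 as both carbinol epimers. Mesylation (MsCl, Et3N, CH2Cl2, 0 °C) to the corresponding methanesulfonate F13 and elimination with DBU should give the (E)-enone 20.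

Further compounds
F1 | step 4 | salicylaldehyde | O=Cc1ccccc1O
F2 | step 4 | 2-(triisopropylsilyloxy)benzaldehyde | CC(C)[Si](C(C)C)(C(C)C)Oc1ccccc1C=O
F3 | step 4 | racemic 3-methyl-1-[2-(triisopropylsilyloxy)phenyl]but-2-en-1-ol | CC(C)[Si](C(C)C)(C(C)C)Oc1ccccc1C(O)C=C(C)C
F4 | step 4 | (S)-[(2S)-3,3-dimethyloxiran-2-yl][2-(triisopropylsilyloxy)phenyl]methanol (erythro, discarded) | CC(C)[Si](C(C)C)(C(C)C)Oc1ccccc1[C@H](O)[C@@H]1OC1(C)C
F5 | step 4 | (S)-3-methyl-1-[2-(triisopropylsilyloxy)phenyl]but-2-en-1-ol | CC(C)[Si](C(C)C)(C(C)C)Oc1ccccc1[C@@H](O)C=C(C)C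
F6 | step 4 | (R)-[(2S)-3,3-dimethyloxiran-2-yl][2-(triisopropylsilyloxy)phenyl]methanol (threo) | CC(C)[Si](C(C)C)(C(C)C)Oc1ccccc1[C@@H](O)[C@@H]1OC1(C)C
F7 | step 4 | (2R,3R)-2-(2-hydroxypropan-2-yl)-2,3-dihydro-1-benzofuran-3-ol | c1ccc2c(c1)[C@@H](O)[C@H](C(C)(C)O)O2
F8 | step 1 | methyl 2-methyl-2-(triethylsilyloxy)propanoate | COC(=O)C(C)(C)O[Si](CC)(CC)CC
F9 | step 1 | 2-methyl-2-(triethylsilyloxy)propanal | O=CC(C)(C)O[Si](CC)(CC)CC
F10 | step 1 | racemic 2-[2-(triethylsilyloxy)propan-2-yl]-4H-1,3-benzodioxine | c1ccc2c(c1)COC(C(C)(C)O[Si](CC)(CC)CC)O2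
F11 | step 11 | (2R,3R)-3-(triethylsilyloxy)-2-[2-(triethylsilyloxy)propan-2-yl]-2,3-dihydro-1-benzofuran-5-carbaldehyde | O=Cc1ccc2c(c1)[C@@H](O[Si](CC)(CC)CC)[C@H](C(C)(C)O[Si](CC)(CC)CC)O2
F12 | step 11 | 1-[2,4-bis(tert-butyldimethylsilyloxy)-3-(3-methylbut-2-en-1-yl)phenyl]-3-hydroxy-3-{(2R,3R)-3-(triethylsilyloxy)-2-[2-(triethylsilyloxy)propan-2-yl]-2,3-dihydro-1-benzofuran-5-yl}propan-1-one | CC(C)=CCc1c(O[Si](C)(C)C(C)(C)C)ccc(C(=O)CC(O)c2ccc3c(c2)[C@@H](O[Si](CC)(CC)CC)[C@H](C(C)(C)O[Si](CC)(CC)CC)O3)c1O[Si](C)(C)C(C)(C)C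
F13 | step 11 | methanesulfonate of F12 | CC(C)=CCc1c(O[Si](C)(C)C(C)(C)C)ccc(C(=O)CC(OS(C)(=O)=O)c2ccc3c(c2)[C@@H](O[Si](CC)(CC)CC)[C@H](C(C)(C)O[Si](CC)(CC)CC)O3)c1O[Si](C)(C)C(C)(C)C
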